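A small substrate charge of 0.20 M stood in the theta run beside 1 M of reagent in the second phase, and that run read more target in percent of its charge at 40.0 h than the eta and gamma runs read at their last readings, so two settings differed and I built the flask from that difference.

| flask | substrate | reagent in the second phase | remark | time | volume of the second phase over the first |
|---|---|---|---|---|---|
| eta | 0.40 M | 0.50 M | run made earlier |  |  |
| gamma | 0.40 M | 0.75 M | run made earlier |  |  |
| theta | 0.20 M | 1 M | run made earlier |  |  |
| flask | 0.40 M | 1.00 M |  | 3.0 d | 2.0 |

| run | time / h | target / % |
|---|---|---|
| eta | 3.00 | 0 |
| eta | 8.00 | 0.4 |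
| eta | 15.0 | 1.3 |
| eta | 25.0 | 2.2 |
| eta | 30.0 | 4.1 |
| eta | 40.0 | 3.8 |
| gamma | 3.00 | 0.6 |
| gamma | 8.00 | 1.2 |
| gamma | 15.0 | 1.8 |
| gamma | 25.0 | 3.1 |
| gamma | 30.0 | 4.6 |
| gamma | 40.0 | 5.2 |
| theta | 4.00 | 1.6 |
| theta | 10.0 | 2.4 |
| theta | 20.0 | 4.5 |
| theta | 30.0 | 8.2 |
| theta | 40.0 | 9.4 |

(standard deviation of a reading: 0.5 percentage points)

- in the second phase: reagent in the second phase; everything else is in the first
- charges count per volume of the first phase; a concentration in a rate is the amount of a species over the volume of its own phase; every rate counts per litre of the first phase
- the earlier runs hold the two phases in the same ratio of volumes as the flask asked about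

1. target at 3.0 d, in percent of the substrate charged
2. the change that raises the amount of target at 3.0 d, in percent of the substrate charged most ("none" if none brings more than 2 percentage points) (Friday's / Tuesday's / none)
3. amount of target at 3.0 d, in percent of the substrate charged, after Friday's

- Friday's: doubling the amount of reagent in the second phase, all else as stated
- Tuesday's: doubling the transfer coefficient of the reagent in the second phase, all else as stated

1. The main step alone. I took it as pseudo-first-order in substrate and proportional to the reagent charge. Scaled to 1.00 M of reagent, the last readings of the eta and gamma runs became 7.60% and 6.93%, with mean 7.27%. A straight line to 3.0 d gave 13.1%.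

2. One more process. The main step alone would put the theta run at that same mean, but it read 9.4%, a ratio of 1.29. So I added a loss second order in substrate and named loss time the time in which this loss by itself halves a charge of 0.40 M; I reckoned it as 24.1 h. The fraction left is then one over one plus time over loss time, and I let the value at mid-run stand for the whole run. The theta charge, half the others, has its loss time doubled, and the loss time above is the one that returns that ratio. The readings carry the loss, so with it taken out of them I reckoned the flask at 24.0%, and with it put back for the flask's time at 9.60%.

3. The rest. I kept proportionality in reagent and added nothing else, so Friday's gave me 19.2%, and I chose it.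

The forecast gave 12.8%, Friday's and 24%, reading the rate as “slightly below first order in substrate”.

The flask gave 9.70%. Friday's won, with 4.8 percentage points against 2.2 points, and reached 14.5%, below the forecast's figure and mine.

    2 substrate → self-condensation product (k = 1.70 × 10⁻⁵ L mol⁻¹ s⁻¹)
    reagent in the reaction phase → decomposed reagent (k = 7.50 × 10⁻⁶ s⁻¹)
    reagent in the reaction phase + target → over-reacted product (k = 1.50 × 10⁻⁵ L mol⁻¹ s⁻¹)
    substrate + reagent in the reaction phase → target (k = 1.60 × 10⁻⁵ L mol⁻¹ s⁻¹)
    reagent in the reaction phase ⇌ reagent in the second phase, rate k5*([reagent in the reaction phase] - [reagent in the second phase]/K5) per volume of the first phase (partition coefficient = 2.50, kL = 1.40 × 10⁻⁵ s⁻¹)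

At 1.02 d the flask's substrate went 4.1 times as fast into self-condensation product as into target. At 3.00 d the flask held 70.6% self-condensation product, each counted as the two substrate it holds, and 17.7% substrate, where my loss time, reckoned for that loss by itself, had left 25.1%. For the neighbour charged with 1.6 M of substrate, the loss time falls to 6.03 h, a quarter of mine, and the mid-run reckoning gives 3.44%; at 3.00 d that neighbour holds 3.62% target.

All runs were computed for an exercise; noise was put on by code.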